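The constants belong to no real substance; what happens was integrated by code.

A stirred flow tank and a closed flask receive the same charge of Z for the same 30 s. Two of us dispute whether the vessel changes how much E escapes capture by Z, which forms Z.E with constant k = 0.0893 /M/s.

- Saturday's: Z 0.20 M; one stirred flow tank at steady state, fed with the mixture as stated, mean residence time 30 s
- Friday's: Z 0.20 M; time 30 s; everything together in a closed stirred flask, run for 30 s

1. the set-up with the highest share of E in all that became E or Z.E, at the outlet or at the end ("none" if the first two lie within 2 percentage points) (Saturday's / Friday's / none)
2. share of E in all that became E or Z.E, at the outlet or at the end, Saturday's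
3. share of E in all that became E or Z.E, at the outlet or at the end, Friday's

- percent here means Z units held: one Z.E counts as two
- the stated concentrations are those of everything mixed, before any reaction; amounts are the same in each set-up
- run time (Friday's): 30 s

    Z → D (k1 = 0.0191 /s)
    D → Q (k2 = 0.0768 /s)
    Q ⇌ E (K3 = 14.6, k3 = 0.134 /s)
    D → E (k4 = 0.0540 /s)
    D → L (k5 = 0.0913 /s)
    Z + E → Z.E (k6 = 0.0893 /M/s)

We share one measure, the capture ratio C: Z units held in Z.E per Z unit held in E, so the share asked is 1/(1+C). We also share a pseudo-first-order form, C = 2·k·[Z]·a, where [Z] is free Z and a is the mean age of the E present.

My colleague keeps [Z] at its charge and sets a to 30 s in both vessels. That gives C = 1.07 and 48.3 % twice, hence "none".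

I let Z decay by Z → D, with constant 0.0191 /s. In Saturday's tank, E and Z.E leave by the same flow, so a is the residence time, C = 0.681 and the share is 59.5 %.

In Friday's flask, D lasts about 4.50 s, far shorter than Z's 52.4 s, so E is fed nearly steadily and a is about half the run. With [Z] taken at the end of the run, this flask's capture ratio is 0.302, and the share is 76.8 %.

The forecast also names Friday's, with slightly different figures: 60.4 % for the tank and 76 % for the flask. It argues that E builds late in the flask, “leaving less time for capture”.

The simulation gives Friday's: 60.4 % in Saturday's tank and 76.0 % in Friday's flask.

Friday's share, read back, means C = 0.316, against my 0.302. At 12.8 s in Friday's flask, D was made 0.986 times as fast as it was used up. Between 15.0 s and 30.0 s, E rose from 6.83 % to 15.9 % of the Z charged and Z.E from 1.15 % to 5.01 %, while Z fell from 74.6 % to 54.3 %. For the same flask read at 20 s, my reckoning gives C = 0.244 and a share of 80.4 %; the computed share is 82.0 %.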